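The route rests on closing the cyclohexane ring at the C4–C5 bond (quinic acid numbering), the bond between the two trans acyloxy-bearing carbons. The precursor is an acyclic keto aldehyde whose quaternary C1 carries its oxygen and carboxyl carbon locked in a pivalaldehyde-derived dioxolanone. An (S)-proline-catalysed intramolecular aldol addition of its alkoxymethyl ketone (C3, C4) to the aldehyde (C5) closes the carbocycle and sets the trans C4–O/C5–O pair in one operation; it exploits the contiguous C3–C4–C5 oxygenation, an α-alkoxy ketone aldol retron. An Evans–Tishchenko reduction then sets C3 while delivering the first galloyl unit to O5, and O3 and O4 are acylated in turn.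

Key step: step 5

Remark: (S)-2-hydroxypent-4-enoic acid (5) is taken as a commercial compound. Ring atoms are numbered as in quinic acid throughout (C1 quaternary; C3, C4, C5 oxygenated; O3 and O4 cis to each other and to O1, O4 and O5 trans, O5 cis to the carboxyl carbon). "Quinic acid pivalaldehyde acetal" means the spiro 2-tert-butyl-1,3-dioxolan-4-one closed across O1 and the carboxyl group (a 2-tert-butyl-1,3-dioxaspiro[4.5]decan-4-one), acetal carbon S.

Step 1
Reactants: 1 3-bromo-2-(bromomethyl)prop-1-ene; 2 4-methoxybenzyl alcohol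
Product: 4 4-methoxybenzyl 2-(bromomethyl)prop-2-en-1-yl ether, via sodium 4-methoxybenzyl oxide 3 (not isolated)
Conditions: NaH, THF, 0 °C; then 1 (3 equiv), 0 → 20 °C
Reagents that add atoms: none
Why: Williamson ether synthesis in which alkoxide 3 displaces one of the two equivalent allylic bromides of 1 (direct and allylic displacement give the same ether), the excess of 1 holding back the bis-ether, and no stereocentre is involved.

Step 2
Reactants: 5 (S)-2-hydroxypent-4-enoic acid
Product: 6 (2S,5S)-2-tert-butyl-5-(prop-2-en-1-yl)-1,3-dioxolan-4-one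
Conditions: t-BuCHO, TsOH·H2O (cat.), H2SO4 (cat.), pentane, reflux, water separator; cis isomer separated
Reagents that add atoms: pivalaldehyde, CC(C)(C)C=O
Why: Acid-catalysed acetalisation with azeotropic removal of water (first stage of the self-regeneration of stereocentres) closes the 1,3-dioxolan-4-one without touching the carbinol centre of 5; the new acetal centre should form mainly cis to the allyl group, and the cis isomer is separated.

Step 3
Reactants: 6 (2S,5S)-2-tert-butyl-5-(prop-2-en-1-yl)-1,3-dioxolan-4-one; 4 4-methoxybenzyl 2-(bromomethyl)prop-2-en-1-yl ether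
Product: 8 (2S,5R)-2-tert-butyl-5-(2-{[(4-methoxyphenyl)methoxy]methyl}prop-2-en-1-yl)-5-(prop-2-en-1-yl)-1,3-dioxolan-4-one, via lithium enolate 7 (not isolated)
Conditions: LiN(i-Pr)2, THF, −78 °C; then 4, −78 → −30 °C
Reagents that add atoms: none
Why: Dioxolanone enolate alkylation (self-regeneration of stereocentres) in which the ring carbon becomes trigonal in 7 while the acetal centre persists and its tert-butyl group sends the allylic bromide 4 to the opposite face, so the new arm takes the place of the former hydrogen and the quaternary centre (future C1) is set with the allyl group cis to tert-butyl.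

Step 4
Reactants: 8 (2S,5R)-2-tert-butyl-5-(2-{[(4-methoxyphenyl)methoxy]methyl}prop-2-en-1-yl)-5-(prop-2-en-1-yl)-1,3-dioxolan-4-one
Product: 10 (2S,5R)-2-tert-butyl-5-{3-[(4-methoxyphenyl)methoxy]-2-oxopropyl}-5-(2-oxoethyl)-1,3-dioxolan-4-one, via bis-ozonide 9 (not isolated)
Conditions: O3, CH2Cl2, −78 °C, Sudan red 7B as end-point indicator; then PPh3, −78 → 20 °C
Reagents that add atoms: ozone, [O-][O+]=O
Why: Ozonolysis by the Criegee mechanism cleaves both terminal C=C bonds to the bis-ozonide 9, which PPh3 reduces to the aldehyde (C5) and the alkoxymethyl ketone (C3, C4) under neutral conditions, the indicator stopping the ozone before it can attack the 4-methoxybenzyl ether, so the acylal and the quaternary centre stay untouched.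

Step 5
Reactants: 10 (2S,5R)-2-tert-butyl-5-{3-[(4-methoxyphenyl)methoxy]-2-oxopropyl}-5-(2-oxoethyl)-1,3-dioxolan-4-one
Product: 12 (2S,5R,8S,9R)-2-tert-butyl-9-hydroxy-8-[(4-methoxyphenyl)methoxy]-1,3-dioxaspiro[4.5]decane-4,7-dione, via proline enamine 11 (not isolated)
Conditions: (S)-proline (30 mol %), DMSO, 20 °C, high dilution (0.02 M)
Reagents that add atoms: none
Why: (S)-Proline condenses with the ketone of 10 to the (E)-enamine 11 on the α-carbon that bears the 4-methoxybenzyloxy group, this carbon (C4) adds to the tethered aldehyde (C5) while the carboxylic acid protonates the aldehyde oxygen, and hydrolysis of the iminium ion releases 12 and the catalyst. The closest known reaction types are the Hajos–Parrish intramolecular aldolisation and the proline-catalysed aldol addition of O-protected hydroxyacetone donors, which react at the oxygenated α-carbon. The six-membered carbocycle closes in the 6-(enolendo)-exo-trig mode, and no other ring is available, because the enamine toward C2 and the enamine of the aldehyde could only close four-membered rings. C4 is set by the catalyst, whose carboxylic acid steers the aldehyde onto one face of the (E)-enamine as with hydroxyacetone donors, and C5 follows from the ring: with the acid-bound aldehyde oxygen held on the nitrogen side, the tether must take the place that the aldehyde hydrogen has in the intermolecular reaction, so the C4–O and C5–O bonds are anti-periplanar in the closing ring and should emerge trans. With C1 fixed, this catalyst-preferred arrangement places O5 on the face of the C1 carboxyl carbon, which is also the 1,3-anti relation to the C1–O bond that a β-alkoxy aldehyde favours, so substrate and catalyst should reinforce each other. The step needs addition without dehydration, retro-aldol cleavage or β-elimination of the C1 oxygen, which the near-neutral medium, room temperature and high dilution are meant to secure.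

Step 6
Reactants: 12 (2S,5R,8S,9R)-2-tert-butyl-9-hydroxy-8-[(4-methoxyphenyl)methoxy]-1,3-dioxaspiro[4.5]decane-4,7-dione; 13 3,4,5-tris(benzyloxy)benzaldehyde
Product: 15 4-O-(4-methoxybenzyl)-5-O-[3,4,5-tris(benzyloxy)benzoyl]quinic acid pivalaldehyde acetal (3-OH free), via samarium-bound hemiacetal 14 (not isolated)
Conditions: 13 (4 equiv) premixed with SmI2 (30 mol %), THF, 20 °C; then 12, −10 °C
Reagents that add atoms: none
Why: Evans–Tishchenko reduction, in which the 5-hydroxyl adds to aldehyde 13 on trivalent samarium to give hemiacetal 14, whose carbinol hydrogen passes as hydride within a six-membered chelate to the C3 carbonyl on the face of O5 (through the ring conformer with O5 axial), so that the aldehyde carbon ends as the O5 ester and the new 3-hydroxyl is set trans to O5 (1,3-anti) and cis to O4 and O1 as in quinic acid; premixing SmI2 with 13 consumes the divalent samarium before the α-alkoxy ketone is added.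

Step 7
Reactants: 15 4-O-(4-methoxybenzyl)-5-O-[3,4,5-tris(benzyloxy)benzoyl]quinic acid pivalaldehyde acetal; 16 3,4,5-tris(benzyloxy)benzoic acid
Product: 17 4-O-(4-methoxybenzyl)-3,5-bis-O-[3,4,5-tris(benzyloxy)benzoyl]quinic acid pivalaldehyde acetal
Conditions: 16 (1.5 equiv), EDC·HCl, DMAP, CH2Cl2, 20 → 35 °C
Reagents that add atoms: none
Why: Steglich esterification of the only free hydroxyl (axial O3) with the carbodiimide-activated acid 16 under DMAP catalysis; no stereocentre is touched, and an ester shift between O5 and O3 is unlikely across the trans-1,3 relation and would in any case lead to the same diester.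

Step 8
Reactants: 17 4-O-(4-methoxybenzyl)-3,5-bis-O-[3,4,5-tris(benzyloxy)benzoyl]quinic acid pivalaldehyde acetal
Product: 18 3,5-bis-O-[3,4,5-tris(benzyloxy)benzoyl]quinic acid pivalaldehyde acetal (4-OH free)
Conditions: DDQ, CH2Cl2/pH 7 phosphate buffer (10:1), 0 → 20 °C
Reagents that add atoms: none
Why: Oxidative cleavage of the 4-methoxybenzyl ether by DDQ (hydride abstraction from the electron-rich benzylic position, capture of the oxocarbenium ion by water and collapse of the hemiacetal) frees O4 under buffered neutral conditions, the benzyl aryl ethers, the esters and the acylal being inert, and an ester shift to O4 would be harmless because step 9 places the same acyl group on whichever hydroxyl remains.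

Step 9
Reactants: 18 3,5-bis-O-[3,4,5-tris(benzyloxy)benzoyl]quinic acid pivalaldehyde acetal; 16 3,4,5-tris(benzyloxy)benzoic acid
Product: 19 3,4,5-tris-O-[3,4,5-tris(benzyloxy)benzoyl]quinic acid pivalaldehyde acetal
Conditions: 16 (2 equiv), EDC·HCl, DMAP, CH2Cl2, 35 °C
Reagents that add atoms: none
Why: Steglich esterification of the remaining equatorial 4-hydroxyl, which lies between two aroyloxy groups and therefore needs an excess of activated acid, while the tertiary C1 oxygen and the carboxyl group stay masked in the dioxolanone and no stereocentre is touched.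

Step 10
Reactants: 19 3,4,5-tris-O-[3,4,5-tris(benzyloxy)benzoyl]quinic acid pivalaldehyde acetal
Product: 20 3,4,5-tris-O-[3,4,5-tris(benzyloxy)benzoyl]quinic acid
Conditions: CF3CO2H/H2O (9:1), CH2Cl2, 0 → 20 °C
Reagents that add atoms: none
Why: Acid-catalysed hydrolysis of the acylal (acetal cleavage through the tert-butyl-substituted oxocarbenium ion, the oxygen of water ending in pivalaldehyde) frees the tertiary hydroxyl and the carboxylic acid, while benzoate-type esters should withstand aqueous CF3CO2H at room temperature and any loss of benzyl ethers is harmless at this stage.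

Step 11
Reactants: 20 3,4,5-tris-O-[3,4,5-tris(benzyloxy)benzoyl]quinic acid
Product: 21 3,4,5-tri-O-galloylquinic acid (CNP0148451.1)
Conditions: H2 (1 atm), Pd/C, THF/MeOH, 20 °C
Reagents that add atoms: none
Why: Hydrogenolysis of the nine benzyl aryl ethers over Pd/C gives the free pyrogallol units, and the esters, the acid and the four stereocentres are not affected.

Compound list
1 | 3-bromo-2-(bromomethyl)prop-1-ene | C=C(CBr)CBr | starting material
2 | 4-methoxybenzyl alcohol | OCc1ccc(OC)cc1 | starting material
3 | sodium 4-methoxybenzyl oxide | [Na+].[O-]Cc1ccc(OC)cc1 | intermediate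
4 | 4-methoxybenzyl 2-(bromomethyl)prop-2-en-1-yl ether | C=C(CBr)COCc1ccc(OC)cc1 | intermediate
5 | (S)-2-hydroxypent-4-enoic acid | C=CC[C@H](O)C(=O)O | starting material
6 | (2S,5S)-2-tert-butyl-5-(prop-2-en-1-yl)-1,3-dioxolan-4-one (tert-butyl and allyl cis) | C=CC[C@@H]1O[C@H](C(C)(C)C)OC1=O | intermediate
7 | lithium enolate of 6, lithium (2S)-2-tert-butyl-5-(prop-2-en-1-yl)-1,3-dioxol-4-olate | [Li]OC1=C(CC=C)O[C@H](C(C)(C)C)O1 | intermediate
8 | (2S,5R)-2-tert-butyl-5-(2-{[(4-methoxyphenyl)methoxy]methyl}prop-2-en-1-yl)-5-(prop-2-en-1-yl)-1,3-dioxolan-4-one (new arm trans to tert-butyl) | C=CC[C@]1(CC(=C)COCc2ccc(OC)cc2)O[C@H](C(C)(C)C)OC1=O | intermediate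
9 | bis-ozonide of 8 (both C=C bonds as 1,2,4-trioxolanes, mixture of epimers at the trioxolane carbons) | C(C2OCOO2)[C@]1(CC2(COCc3ccc(OC)cc3)OCOO2)O[C@H](C(C)(C)C)OC1=O | intermediate
10 | (2S,5R)-2-tert-butyl-5-{3-[(4-methoxyphenyl)methoxy]-2-oxopropyl}-5-(2-oxoethyl)-1,3-dioxolan-4-one | O=CC[C@]1(CC(=O)COCc2ccc(OC)cc2)O[C@H](C(C)(C)C)OC1=O | intermediate
11 | (E)-enamine of the ketone of 10 with (S)-proline (C=C toward the alkoxy-bearing carbon, N trans to the 4-methoxybenzyloxy group) | O=CC[C@]1(C/C(=C\OCc2ccc(OC)cc2)N2CCC[C@H]2C(=O)O)O[C@H](C(C)(C)C)OC1=O | intermediate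
12 | (2S,5R,8S,9R)-2-tert-butyl-9-hydroxy-8-[(4-methoxyphenyl)methoxy]-1,3-dioxaspiro[4.5]decane-4,7-dione, the pivalaldehyde acetal of 4-O-(4-methoxybenzyl)-3-dehydroquinic acid (O4 and 5-OH trans, 5-OH cis to the lactone carbonyl carbon) | O[C@@H]1C[C@]2(CC(=O)[C@H]1OCc1ccc(OC)cc1)O[C@H](C(C)(C)C)OC2=O | intermediate
13 | 3,4,5-tris(benzyloxy)benzaldehyde | O=Cc1cc(OCc2ccccc2)c(OCc2ccccc2)c(OCc2ccccc2)c1 | starting material
14 | hemiacetal of the 5-hydroxyl of 12 with aldehyde 13 (held on trivalent samarium in the flask, drawn metal-free; mixture of epimers at the hemiacetal carbon) | OC(O[C@@H]1C[C@]2(CC(=O)[C@H]1OCc1ccc(OC)cc1)O[C@H](C(C)(C)C)OC2=O)c1cc(OCc2ccccc2)c(OCc2ccccc2)c(OCc2ccccc2)c1 | intermediate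
15 | 4-O-(4-methoxybenzyl)-5-O-[3,4,5-tris(benzyloxy)benzoyl]quinic acid pivalaldehyde acetal (3-OH free; acetal carbon S, ring centres as in (−)-quinic acid) | O=C(O[C@@H]1C[C@]2(C[C@@H](O)[C@H]1OCc1ccc(OC)cc1)O[C@H](C(C)(C)C)OC2=O)c1cc(OCc2ccccc2)c(OCc2ccccc2)c(OCc2ccccc2)c1 | intermediate
16 | 3,4,5-tris(benzyloxy)benzoic acid | OC(=O)c1cc(OCc2ccccc2)c(OCc2ccccc2)c(OCc2ccccc2)c1 | starting material
17 | 4-O-(4-methoxybenzyl)-3,5-bis-O-[3,4,5-tris(benzyloxy)benzoyl]quinic acid pivalaldehyde acetal (acetal carbon S, ring centres as in (−)-quinic acid) | O=C(O[C@@H]1C[C@]2(C[C@@H](OC(=O)c3cc(OCc4ccccc4)c(OCc4ccccc4)c(OCc4ccccc4)c3)[C@H]1OCc1ccc(OC)cc1)O[C@H](C(C)(C)C)OC2=O)c1cc(OCc2ccccc2)c(OCc2ccccc2)c(OCc2ccccc2)c1 | intermediate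
18 | 3,5-bis-O-[3,4,5-tris(benzyloxy)benzoyl]quinic acid pivalaldehyde acetal (4-OH free; acetal carbon S, ring centres as in (−)-quinic acid) | O=C(O[C@@H]1C[C@]2(C[C@@H](OC(=O)c3cc(OCc4ccccc4)c(OCc4ccccc4)c(OCc4ccccc4)c3)[C@H]1O)O[C@H](C(C)(C)C)OC2=O)c1cc(OCc2ccccc2)c(OCc2ccccc2)c(OCc2ccccc2)c1 | intermediate
19 | 3,4,5-tris-O-[3,4,5-tris(benzyloxy)benzoyl]quinic acid pivalaldehyde acetal (acetal carbon S, ring centres as in (−)-quinic acid) | O=C(O[C@@H]1C[C@]2(C[C@@H](OC(=O)c3cc(OCc4ccccc4)c(OCc4ccccc4)c(OCc4ccccc4)c3)[C@H]1OC(=O)c1cc(OCc3ccccc3)c(OCc3ccccc3)c(OCc3ccccc3)c1)O[C@H](C(C)(C)C)OC2=O)c1cc(OCc2ccccc2)c(OCc2ccccc2)c(OCc2ccccc2)c1 | intermediate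
20 | 3,4,5-tris-O-[3,4,5-tris(benzyloxy)benzoyl]-(−)-quinic acid (1-OH and CO2H free) | O=C(O[C@@H]1C[C@](O)(C(=O)O)C[C@@H](OC(=O)c2cc(OCc3ccccc3)c(OCc3ccccc3)c(OCc3ccccc3)c2)[C@H]1OC(=O)c1cc(OCc2ccccc2)c(OCc2ccccc2)c(OCc2ccccc2)c1)c1cc(OCc2ccccc2)c(OCc2ccccc2)c(OCc2ccccc2)c1 | intermediate
21 | 3,4,5-tri-O-galloyl-(−)-quinic acid (CNP0148451.1) | O=C(O[C@@H]1C[C@](O)(C(=O)O)C[C@@H](OC(=O)c2cc(O)c(O)c(O)c2)[C@H]1OC(=O)c1cc(O)c(O)c(O)c1)c1cc(O)c(O)c(O)c1 | target

Total step count: 11. Longest linear sequence: 10 steps (steps 2 to 11, from 5 to 21); step 1 is a one-step side branch that joins at step 3.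

Steps most likely to fail

Step 5 (key aldol cyclisation). The secondary amine may also form the enamine of the unbranched aldehyde, which can expel the C1 acetal oxygen by β-elimination or condense with a second molecule. The aldol product may lose the same oxygen from the C2 side. Facial selectivity may erode if the C1 centre and the catalyst do not reinforce each other. The fallback replaces enamine catalysis by a Lewis-acid cyclisation through an open transition state. It sets out from 10. Aldehyde-selective acetalisation with allyloxytrimethylsilane and catalytic Me3SiOTf in CH2Cl2 at −78 °C should give the keto diallyl acetal F1. Me3SiOTf and Et3N should then convert the ketone into the (Z)-trimethylsilyl enol ether F2 on the alkoxy-bearing side. Catalytic Me3SiOTf at −78 °C triggers an intramolecular Mukaiyama addition of the enol ether to the allyl oxocarbenium ion. In the chair with the C4 alkoxy group, the C5 allyloxy group and the lactone carbonyl carbon all equatorial this should give the trans 5-O-allyl ketone F3. Hydrogen-activated [Ir(cod)(PMePh2)2]PF6 in THF at 20 °C should isomerise the allyl ether to the 5-O-(prop-1-en-1-yl) ether F4. Dilute aqueous HCl in acetone hydrolyses the enol ether and returns to the route at 12.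

Step 6 (Evans–Tishchenko reduction). Hydride transfer needs a conformer of the cyclohexanone with O5 axial, so the reaction may be slow, and the samarium alkoxide may instead trigger retro-aldol cleavage or β-elimination. The fallback separates reduction and acylation. It sets out from 12. Me4NBH(OAc)3 in MeCN/AcOH at −30 °C (Evans–Saksena reduction, hydride delivered from boron bound to O5) should give the 1,3-anti diol F5. Esterification with one equivalent of 16 (EDC·HCl, DMAP, CH2Cl2, 0 °C) should occur at the equatorial, less hindered 5-hydroxyl and returns to the route at 15. Imperfect site selectivity would not be harmful, since step 7 acylates O3 in any case.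

Step 10 (late acylal hydrolysis). The acylal at the quaternary carbon may hydrolyse too slowly under acid mild enough for the three aryl esters, and stronger acid may cleave or shift galloyl groups. The fallback replaces acid-catalysed acetal cleavage by nucleophilic opening of the lactone carbonyl. It sets out from 19. Me3SnOH in 1,2-dichloroethane at 60 °C should attack the dioxolanone carbonyl, the most electrophilic acyl group present, rather than the electron-rich, hindered aryl esters. The hemiacetal oxide that is expelled loses pivalaldehyde, and work-up with dilute HCl returns to the route at 20. No new compound is made on the way.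

Further compounds
F1 | step 5 | (2S,5R)-5-[2,2-bis(prop-2-en-1-yloxy)ethyl]-2-tert-butyl-5-{3-[(4-methoxyphenyl)methoxy]-2-oxopropyl}-1,3-dioxolan-4-one | C=CCOC(OCC=C)C[C@]1(CC(=O)COCc2ccc(OC)cc2)O[C@H](C(C)(C)C)OC1=O
F2 | step 5 | (Z)-trimethylsilyl enol ether of F1 (C=C toward the alkoxy-bearing carbon) | C=CCOC(OCC=C)C[C@]1(C/C(O[Si](C)(C)C)=C/OCc2ccc(OC)cc2)O[C@H](C(C)(C)C)OC1=O
F3 | step 5 | 5-O-allyl ether of 12 (trans 4,5-dialkoxy ketone) | C=CCO[C@@H]1C[C@]2(CC(=O)[C@H]1OCc1ccc(OC)cc1)O[C@H](C(C)(C)C)OC2=O
F4 | step 5 | 5-O-(prop-1-en-1-yl) ether of 12 (mixture of alkene isomers) | CC=CO[C@@H]1C[C@]2(CC(=O)[C@H]1OCc1ccc(OC)cc1)O[C@H](C(C)(C)C)OC2=O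
F5 | step 6 | 4-O-(4-methoxybenzyl)quinic acid pivalaldehyde acetal (3-OH and 5-OH free, 3-OH axial) | O[C@@H]1C[C@]2(C[C@@H](O)[C@H]1OCc1ccc(OC)cc1)O[C@H](C(C)(C)C)OC2=O
F0 | step 10 | none | none
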